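**Retrosynthetic overview**
1. The last C–C bond is the aryl–carbonyl bond C6–C(=O). The dihydrocinnamoyl unit is first parked on the phenolic O7 as an ester (a bond absent from the target) and then moved to C6 by an anionic Fries rearrangement started by iodine–lithium exchange at C6.
2. Enabling feature: the free OH on C7 of the benzo ring is the direct ortho neighbour of the acylated C6 (O7–C7–C6–C=O, an ortho-hydroxyaryl ketone), so O7 can serve as a temporary anchor. C8 (prenyl), C4a and C8a are substituted, so C6 is the only site for the iodine and the carbanion.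
3. Aryl half: the C2v-symmetric resorcinol core allows two successive directed ortho-metalations, placing prenyl between the two oxygens (future C8) and iodine at the future C6 without a regiochemical choice.
4. Ring order: the benzene ring is purchased (resorcinol); the pyran ring is closed by prenal condensation/oxa-6π electrocyclisation at the only free activated carbon; a four-membered oxete ring is closed and reopened within the key step.
5. Acyl half: 3-(4-hydroxyphenyl)propanoic acid carried as its aryl silyl ether; desilylation ends the route.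

Key step: step 8

Remark: the target has no stereocentre and no stereogenic double bond (its SMILES carries no stereodescriptor), so it is achiral and no enantiocontrol is needed; the stereocentres of two transient racemic intermediates disappear again.

**Step 1**
Reactants: 1 resorcinol
Product: 2 1,3-bis(methoxymethoxy)benzene
Conditions: NaH, MOMCl, DMF, 0 °C to rt
Reagents that add atoms: chloromethyl methyl ether (MOMCl), COCCl
Why: Williamson-type O-alkylation of both phenoxides should give the bis-acetal, whose OMOM groups serve as ortho-directing groups in steps 2 and 3.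

**Step 2**
Reactants: 2 1,3-bis(methoxymethoxy)benzene, 3 prenyl bromide (1-bromo-3-methylbut-2-ene)
Product: 5 1,3-bis(methoxymethoxy)-2-(3-methylbut-2-en-1-yl)benzene, via aryllithium 4 (not isolated)
Conditions: n-BuLi, THF, 0 °C to rt; then 3, −78 °C to rt
Reagents that add atoms: none
Why: Directed ortho-metalation removes the C2 proton flanked and chelated by both OMOM groups, and the aryllithium should be alkylated at the primary carbon of the allylic bromide (SN2) to give the linear prenyl group.

**Step 3**
Reactants: 5 1,3-bis(methoxymethoxy)-2-(3-methylbut-2-en-1-yl)benzene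
Product: 7 1-iodo-2,4-bis(methoxymethoxy)-3-(3-methylbut-2-en-1-yl)benzene, via aryllithium 6 (not isolated)
Conditions: n-BuLi, TMEDA, THF, −20 to 0 °C; then I2, −78 °C to rt; aq. Na2S2O3
Reagents that add atoms: iodine, II
Why: A second directed ortho-metalation can only occur at C4/C6 (equivalent by symmetry), and iodinolysis of the aryllithium fixes the halogen at the carbon that later receives the acyl group.

**Step 4**
Reactants: 7 1-iodo-2,4-bis(methoxymethoxy)-3-(3-methylbut-2-en-1-yl)benzene
Product: 8 4-iodo-2-(3-methylbut-2-en-1-yl)benzene-1,3-diol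
Conditions: 3 M aq. HCl, MeOH, rt
Reagents that add atoms: none
Why: Acid-catalysed acetal exchange with methanol cleaves both MOM ethers at room temperature, where cyclisation of the prenyl group onto the neighbouring phenol should remain slow.

**Step 5**
Reactants: 8 4-iodo-2-(3-methylbut-2-en-1-yl)benzene-1,3-diol, 9 3-methylbut-2-enal (prenal)
Product: 11 6-iodo-2,2-dimethyl-8-(3-methylbut-2-en-1-yl)-2H-chromen-7-ol, via o-quinone methide 10 (not isolated)
Conditions: ethylenediammonium diacetate (20 mol%), toluene, reflux (Dean–Stark)
Reagents that add atoms: none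
Why: Amine-salt-catalysed Knoevenagel-type C-alkylation at the only free ortho/para carbon (C6 of the diol), dehydration to the o-quinone methide and oxa-6π electrocyclisation (formal [3+3] chromene annulation) can give only one chromene, because C2 and C4 are blocked.

**Step 6**
Reactants: 12 3-(4-hydroxyphenyl)propanoic acid
Product: 14 3-[4-(tert-butyldimethylsilyloxy)phenyl]propanoic acid, via bis-silyl ester 13 (not isolated)
Conditions: TBSCl, imidazole, DMF, rt; then AcOH–THF–H2O (3:1:1), rt
Reagents that add atoms: tert-butyldimethylsilyl chloride (TBSCl), CC(C)(C)[Si](C)(C)Cl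
Why: Silylation of phenol and acid followed by selective hydrolysis of the far more labile silyl ester should leave the aryl silyl ether and free the carboxylic acid.

**Step 7**
Reactants: 11 6-iodo-2,2-dimethyl-8-(3-methylbut-2-en-1-yl)-2H-chromen-7-ol, 14 3-[4-(tert-butyldimethylsilyloxy)phenyl]propanoic acid
Product: 15 6-iodo-2,2-dimethyl-8-(3-methylbut-2-en-1-yl)-2H-chromen-7-yl 3-[4-(tert-butyldimethylsilyloxy)phenyl]propanoate
Conditions: DCC, DMAP (cat.), CH2Cl2, 0 °C to rt
Reagents that add atoms: none
Why: Steglich esterification of the only free hydroxyl (O7) installs the temporary O7–acyl bond next to the iodinated C6.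

**Step 8**
Reactants: 15 6-iodo-2,2-dimethyl-8-(3-methylbut-2-en-1-yl)-2H-chromen-7-yl 3-[4-(tert-butyldimethylsilyloxy)phenyl]propanoate
Product: 18 3-[4-(tert-butyldimethylsilyloxy)phenyl]-1-[7-hydroxy-2,2-dimethyl-8-(3-methylbut-2-en-1-yl)-2H-chromen-6-yl]propan-1-one, via aryllithium 16 (not isolated), via lithium benzoxetolate 17 (not isolated)
Conditions: n-BuLi (1.05 equiv), THF–Et2O, −100 °C, then −78 °C; AcOH quench
Reagents that add atoms: none
Why: Iodine–lithium exchange at C6 with n-BuLi at −100 °C should be faster than addition of n-BuLi to the ester or removal of its α-protons and gives aryllithium 16, whose carbanion lies 1,4 to the carbonyl carbon of the acyl group parked on O7. A 4-exo-trig attack on that carbonyl closes the four-membered lithium benzoxetolate 17 (the only ring formed, closed by C–C bond formation and reopened at once), and ring strain plus the exchange of a C–Li for an O–Li bond drive cleavage of the O7–C bond to the chelated lithium phenoxide of the ortho-hydroxyaryl ketone, which AcOH protonates to 18. The closest known reaction type is the anionic ortho-Fries rearrangement (1,3 O→C acyl shift) started by halogen–metal exchange in ortho-haloaryl esters. No stereocentre remains, since the tetrahedral carbon of racemic 17 returns to a carbonyl and the product is achiral. Site selectivity is absolute because the carbanion can only sit where the iodine was (C6, fixed in step 3) and the acyl transfer is intramolecular from the neighbouring oxygen. Chemoselectivity (exchange before carbonyl addition or enolisation, no second addition to the new ketone) is secured by the fast exchange of an aryl iodide at −100 °C, the near-stoichiometric n-BuLi, and the formation of the ketone as an unreactive lithium chelate.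

**Step 9**
Reactants: 18 3-[4-(tert-butyldimethylsilyloxy)phenyl]-1-[7-hydroxy-2,2-dimethyl-8-(3-methylbut-2-en-1-yl)-2H-chromen-6-yl]propan-1-one
Product: 19 1-[7-hydroxy-2,2-dimethyl-8-(3-methylbut-2-en-1-yl)-2H-chromen-6-yl]-3-(4-hydroxyphenyl)propan-1-one
Conditions: TBAF, AcOH, THF, 0 °C to rt
Reagents that add atoms: none
Why: Fluoride-induced cleavage of the aryl Si–O bond, buffered with acetic acid, should free the second phenol without touching the ketone, the chromene or the prenyl group.

**Compound list**
1 | resorcinol (benzene-1,3-diol) | Oc1cccc(O)c1 | starting material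
2 | 1,3-bis(methoxymethoxy)benzene | COCOc1cccc(OCOC)c1 | intermediate
3 | prenyl bromide (1-bromo-3-methylbut-2-ene) | CC(C)=CCBr | starting material
4 | [2,6-bis(methoxymethoxy)phenyl]lithium | [Li]c1c(OCOC)cccc1OCOC | intermediate
5 | 1,3-bis(methoxymethoxy)-2-(3-methylbut-2-en-1-yl)benzene | COCOc1cccc(OCOC)c1CC=C(C)C | intermediate
6 | [2,4-bis(methoxymethoxy)-3-(3-methylbut-2-en-1-yl)phenyl]lithium | [Li]c1ccc(OCOC)c(CC=C(C)C)c1OCOC | intermediate
7 | 1-iodo-2,4-bis(methoxymethoxy)-3-(3-methylbut-2-en-1-yl)benzene | Ic1ccc(OCOC)c(CC=C(C)C)c1OCOC | intermediate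
8 | 4-iodo-2-(3-methylbut-2-en-1-yl)benzene-1,3-diol | Oc1ccc(I)c(O)c1CC=C(C)C | intermediate
9 | 3-methylbut-2-enal (prenal) | CC(C)=CC=O | starting material
10 | 3-hydroxy-4-iodo-6-(3-methylbut-2-en-1-ylidene)-2-(3-methylbut-2-en-1-yl)cyclohexa-2,4-dien-1-one (o-quinone methide) | CC(C)=CC=C1C=C(I)C(O)=C(CC=C(C)C)C1=O | intermediate
11 | 6-iodo-2,2-dimethyl-8-(3-methylbut-2-en-1-yl)-2H-chromen-7-ol | CC(C)=CCc1c(O)c(I)cc2c1OC(C)(C)C=C2 | intermediate
12 | 3-(4-hydroxyphenyl)propanoic acid | OC(=O)CCc1ccc(O)cc1 | starting material
13 | tert-butyldimethylsilyl 3-[4-(tert-butyldimethylsilyloxy)phenyl]propanoate | CC(C)(C)[Si](C)(C)OC(=O)CCc1ccc(O[Si](C)(C)C(C)(C)C)cc1 | intermediate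
14 | 3-[4-(tert-butyldimethylsilyloxy)phenyl]propanoic acid | OC(=O)CCc1ccc(O[Si](C)(C)C(C)(C)C)cc1 | intermediate
15 | 6-iodo-2,2-dimethyl-8-(3-methylbut-2-en-1-yl)-2H-chromen-7-yl 3-[4-(tert-butyldimethylsilyloxy)phenyl]propanoate | CC(C)=CCc1c(OC(=O)CCc2ccc(O[Si](C)(C)C(C)(C)C)cc2)c(I)cc2c1OC(C)(C)C=C2 | intermediate
16 | [7-({3-[4-(tert-butyldimethylsilyloxy)phenyl]propanoyl}oxy)-2,2-dimethyl-8-(3-methylbut-2-en-1-yl)-2H-chromen-6-yl]lithium | CC(C)=CCc1c(OC(=O)CCc2ccc(O[Si](C)(C)C(C)(C)C)cc2)c([Li])cc2c1OC(C)(C)C=C2 | intermediate
17 | lithium alkoxide of the four-membered cyclic hemiketal (oxete ring fused across C6–C7 of the chromene: C6–C(OLi)(CH2CH2Ar)–O7, Ar = 4-(tert-butyldimethylsilyloxy)phenyl; racemic, transient) | CC(C)=CCc1c2OC(O[Li])(CCc3ccc(O[Si](C)(C)C(C)(C)C)cc3)c2cc2c1OC(C)(C)C=C2 | intermediate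
18 | 3-[4-(tert-butyldimethylsilyloxy)phenyl]-1-[7-hydroxy-2,2-dimethyl-8-(3-methylbut-2-en-1-yl)-2H-chromen-6-yl]propan-1-one | CC(C)=CCc1c(O)c(C(=O)CCc2ccc(O[Si](C)(C)C(C)(C)C)cc2)cc2c1OC(C)(C)C=C2 | intermediate
19 | 1-[7-hydroxy-2,2-dimethyl-8-(3-methylbut-2-en-1-yl)-2H-chromen-6-yl]-3-(4-hydroxyphenyl)propan-1-one (CNP0163015.0) | CC(C)=CCc1c(O)c(C(=O)CCc2ccc(O)cc2)cc2c1OC(C)(C)C=C2 | target

**Step count and risks**
Total step count: 9. Longest linear sequence: 8 steps (steps 1–5 and 7–9, from resorcinol); step 6 is a one-step side branch.

Steps most likely to fail: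

Step 8 (key step). After the iodine–lithium exchange, proton transfer from the ester α-methylene to the aryl carbanion, or addition of butyllithium to the ester carbonyl, could outrun the 1,3-acyl shift, so that the acyl group is lost and de-iodinated chromenol is returned. The fallback replaces the intramolecular transfer by an intermolecular Weinreb ketone synthesis; it sets out from 11 (with 14) and comes back at 18. Phenol 11 would be converted with MOMCl and i-Pr2NEt in CH2Cl2 into 6-iodo-7-(methoxymethoxy)-2,2-dimethyl-8-(3-methylbut-2-en-1-yl)-2H-chromene F1. Acid 14 would be converted with CDI and then MeNHOMe·HCl into N-methoxy-N-methyl-3-[4-(tert-butyldimethylsilyloxy)phenyl]propanamide F2. Iodine–lithium exchange on F1 (n-BuLi, THF, −78 °C) and addition of F2 should give, through the stable chelated tetrahedral adduct, 3-[4-(tert-butyldimethylsilyloxy)phenyl]-1-[7-(methoxymethoxy)-2,2-dimethyl-8-(3-methylbut-2-en-1-yl)-2H-chromen-6-yl]propan-1-one F3. The MOM group ortho to the ketone would then be removed with dilute HCl in MeOH at rt to give 18; should the silyl ether be lost as well, 19 would form directly.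

Step 3. Deprotonation of the benzylic and allylic CH2 of the prenyl group, which lies between the two OMOM groups, could compete with ring lithiation and lead to functionalisation or double-bond migration in the side chain. The fallback abandons carbanion chemistry for electrophilic aromatic substitution; it sets out from 5 and comes back at 7. Treatment of 5 with N-iodosuccinimide in MeCN at 0 °C in the dark should iodinate the ring carbon para to one OMOM and ortho to the other (C4, equivalent to C6), the only activated free ring position, and so give the same iodide 7 without a new intermediate.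

Step 5. Slow C-alkylation of the hindered, iodine-bearing ring could let prenal self-condense under amine catalysis, or let the o-quinone methide dimerise. The fallback uses a boron template in place of amine catalysis; it sets out from 8 (with 9) and comes back at 11. Heating 8, 9 and phenylboronic acid with catalytic AcOH in toluene under water removal should deliver the aldehyde ortho-specifically within a phenoxyboronate and give the cyclic boronate 6-iodo-4-(2-methylprop-1-en-1-yl)-8-(3-methylbut-2-en-1-yl)-2-phenyl-4H-1,3,2-benzodioxaborinin-7-ol F4 (racemic). On continued heating F4 should fragment to the same o-quinone methide 10, which closes to 11.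

**Further compounds**
F1 | step 8 | 6-iodo-7-(methoxymethoxy)-2,2-dimethyl-8-(3-methylbut-2-en-1-yl)-2H-chromene | CC(C)=CCc1c(OCOC)c(I)cc2c1OC(C)(C)C=C2
F2 | step 8 | N-methoxy-N-methyl-3-[4-(tert-butyldimethylsilyloxy)phenyl]propanamide | CON(C)C(=O)CCc1ccc(O[Si](C)(C)C(C)(C)C)cc1
F3 | step 8 | 3-[4-(tert-butyldimethylsilyloxy)phenyl]-1-[7-(methoxymethoxy)-2,2-dimethyl-8-(3-methylbut-2-en-1-yl)-2H-chromen-6-yl]propan-1-one | CC(C)=CCc1c(OCOC)c(C(=O)CCc2ccc(O[Si](C)(C)C(C)(C)C)cc2)cc2c1OC(C)(C)C=C2
F0 | step 3 | none | none
F4 | step 5 | 6-iodo-4-(2-methylprop-1-en-1-yl)-8-(3-methylbut-2-en-1-yl)-2-phenyl-4H-1,3,2-benzodioxaborinin-7-ol (racemic) | CC(C)=CCc1c(O)c(I)cc2c1OB(c1ccccc1)OC2C=C(C)C
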